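**Retrosynthetic overview**
- The last step is removal of the 7,8-acetonide; both rings of the core come from one acyclic dienynone in a single operation.
- Ring B (pyran, key step): oxa-6π electrocyclization of the cross-conjugated 1-oxatriene O=C3–C4=C4a–C8a=C1H2 to a 2H-pyran, then enone tautomerization, which sets C8a.
- Ring A (carbocycle) forms first: 6-exo-dig Michael addition of the methyl ketone enolate (C5) to the ynone carbon C4a.
- The dienynone comes from carbonylative coupling of an enyne ketone (C7/C8 from L-tartrate) with an E-vinyl iodide (C4'/C5' from L-isoleucine, C3' by chelation-controlled MeMgBr addition).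
- Order of ring formation: carbocycle, then pyran.

Assumption: reagents carry no numbers, and metalated species that last only until the quench (enolates, alkoxides, tetrahedral adducts) are treated as part of the reagent's action and are not numbered. Locants C1–C8a refer to the isochromenone core of the target, C1'–C7' to its side chain.

**Step 1**
Reactants: 1 dimethyl (4R,5R)-2,2-dimethyl-1,3-dioxolane-4,5-dicarboxylate
Product: 2 dimethyl (4R,5R)-2,2,4-trimethyl-1,3-dioxolane-4,5-dicarboxylate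
Conditions: LiN(iPr)2 (1.1 equiv), THF/HMPA, −78 °C; then MeI (3 equiv), −78 °C, 24 h
Reagents that add atoms: iodomethane CI
Why: Seebach-type alkylation of the tartrate-acetonide lithium enolate, in which the electrophile enters cis to the neighbouring ester so the trans-diester is kept and the new quaternary centre (future C7, R) is controlled by the untouched tartrate centre (future C8); the enolate is held at −78 °C to avoid β-elimination.

**Step 2**
Reactants: 2 dimethyl (4R,5R)-2,2,4-trimethyl-1,3-dioxolane-4,5-dicarboxylate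
Product: 3 (4R,5R)-N4,N5-dimethoxy-N4,N5,2,2,4-pentamethyl-1,3-dioxolane-4,5-dicarboxamide
Conditions: MeNH(OMe)·HCl (6 equiv), iPrMgCl (12 equiv), THF, −20 → 23 °C
Reagents that add atoms: N,O-dimethylhydroxylamine hydrochloride CNOC.Cl
Why: Double Weinreb amide formation by aminolysis of both esters with ClMgN(OMe)Me; no stereocentre is touched and both carbonyls become mono-addition acceptors.

**Step 3**
Reactants: 3 (4R,5R)-N4,N5-dimethoxy-N4,N5,2,2,4-pentamethyl-1,3-dioxolane-4,5-dicarboxamide; 4 ethynyl(trimethyl)silane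
Product: 5 (4R,5R)-N-methoxy-N,2,2,4-tetramethyl-5-[3-(trimethylsilyl)prop-2-ynoyl]-1,3-dioxolane-4-carboxamide
Conditions: 4 (1.05 equiv), n-BuLi, THF, −78 °C; then 3, −78 °C, 1 h; aq NH4Cl
Reagents that add atoms: none
Why: Weinreb ketone synthesis in which the acetylide attacks only the amide on the CH carbon (the amide on the quaternary carbon is shielded) and the chelated tetrahedral adduct prevents over-addition.

**Step 4**
Reactants: 5 (4R,5R)-N-methoxy-N,2,2,4-tetramethyl-5-[3-(trimethylsilyl)prop-2-ynoyl]-1,3-dioxolane-4-carboxamide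
Product: 6 (4R,5S)-N-methoxy-N,2,2,4-tetramethyl-5-[4-(trimethylsilyl)but-1-en-3-yn-2-yl]-1,3-dioxolane-4-carboxamide
Conditions: Zn, CH2Br2, TiCl4, THF (reagent pre-formed); then 5, CH2Cl2, 0 → 23 °C
Reagents that add atoms: dibromomethane BrCBr
Why: Takai–Lombardo methylenation, whose non-basic Zn/Ti methylene reagent turns the ynone carbonyl into the 1,1-disubstituted enyne (C8a=C1H2) without epimerising the α-alkoxy centre or touching the amide.

**Step 5**
Reactants: 6 (4R,5S)-N-methoxy-N,2,2,4-tetramethyl-5-[4-(trimethylsilyl)but-1-en-3-yn-2-yl]-1,3-dioxolane-4-carboxamide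
Product: 8 1-[(4R,5S)-5-(but-1-en-3-yn-2-yl)-2,2,4-trimethyl-1,3-dioxolan-4-yl]ethan-1-one, via silyl enyne ketone 7 (not isolated)
Conditions: MeMgBr (3 equiv), THF, 0 → 23 °C; aq NH4Cl; then K2CO3 (0.2 equiv), MeOH, 23 °C
Reagents that add atoms: methylmagnesium bromide C[Mg]Br
Why: Weinreb ketone synthesis installs the methyl ketone (C6/C5) and mild methanolysis then cleaves the alkynyl C–Si bond; no stereocentre is affected.

**Step 6**
Reactants: 9 L-isoleucine
Product: 12 (2S,3S)-2-hydroxy-3-methylpentanoic acid, via diazonium carboxylate 10 (not isolated), via alpha-lactone 11 (not isolated)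
Conditions: NaNO2, 1 M H2SO4, H2O, 0 → 23 °C
Reagents that add atoms: water O
Why: Diazotisation of the α-amino acid with carboxylate participation; double inversion through the α-lactone gives net retention at C2.

**Step 7**
Reactants: 12 (2S,3S)-2-hydroxy-3-methylpentanoic acid
Product: 13 (5S)-5-[(2S)-butan-2-yl]-2,2-dimethyl-1,3-dioxolan-4-one
Conditions: Me2C(OMe)2, PPTS (cat.), CH2Cl2, 40 °C
Reagents that add atoms: 2,2-dimethoxypropane COC(C)(C)OC
Why: Acid-catalysed transacetalisation gives the dioxolanone, which masks the hydroxyl and activates the carboxyl for a single nucleophilic addition.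

**Step 8**
Reactants: 13 (5S)-5-[(2S)-butan-2-yl]-2,2-dimethyl-1,3-dioxolan-4-one; 4 ethynyl(trimethyl)silane
Product: 14 (4S,5S)-4-hydroxy-5-methyl-1-(trimethylsilyl)hept-1-yn-3-one
Conditions: 4 (1.05 equiv), n-BuLi, THF, −78 °C; then 13, −78 °C, 30 min; aq NH4Cl at −78 °C; used crude at once
Reagents that add atoms: none
Why: Acetylide addition to the dioxolanone carbonyl gives a hemiketal alkoxide that collapses on work-up to the α-hydroxy ynone with loss of acetone (mono-addition; stereocentres untouched).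

**Step 9**
Reactants: 14 (4S,5S)-4-hydroxy-5-methyl-1-(trimethylsilyl)hept-1-yn-3-one
Product: 16 (3R,4S,5S)-3,5-dimethylhept-1-yne-3,4-diol, via silyl alkyne diol 15 (not isolated)
Conditions: MeMgBr (3.5 equiv), Et2O, −78 → −40 °C; aq NH4Cl; then K2CO3 (0.2 equiv), MeOH, 23 °C
Reagents that add atoms: methylmagnesium bromide C[Mg]Br
Why: Cram-chelate-controlled Grignard 1,2-addition, in which the magnesium alkoxide chelates the carbonyl and methyl attacks from the side of the α-hydrogen (anti to sec-butyl), setting C3' as R; methanolysis then removes the silyl group.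

**Step 10**
Reactants: 16 (3R,4S,5S)-3,5-dimethylhept-1-yne-3,4-diol
Product: 18 (1E,3R,4S,5S)-1-iodo-3,5-dimethylhept-1-ene-3,4-diol, via E-vinylstannane 17 (not isolated)
Conditions: Bu3SnH (1.2 equiv), PdCl2(PPh3)2 (2 mol %), THF, 0 °C; then I2 (1.3 equiv), CH2Cl2, 0 °C
Reagents that add atoms: iodine II; tributyltin hydride CCCC[SnH](CCCC)CCCC (its tin is carried only in 17)
Why: Pd-catalysed syn-hydrostannation puts tin on the terminal carbon, away from the quaternary carbinol, giving the E-vinylstannane, and iododestannylation proceeds with retention of alkene geometry.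

**Step 11**
Reactants: 8 1-[(4R,5S)-5-(but-1-en-3-yn-2-yl)-2,2,4-trimethyl-1,3-dioxolan-4-yl]ethan-1-one; 18 (1E,3R,4S,5S)-1-iodo-3,5-dimethylhept-1-ene-3,4-diol
Product: 19 1-[(4R,5S)-5-[(6E,8R,9S,10S)-8,9-dihydroxy-8,10-dimethyl-5-oxododeca-1,6-dien-3-yn-2-yl]-2,2,4-trimethyl-1,3-dioxolan-4-yl]ethan-1-one
Conditions: PdCl2(PPh3)2 (5 mol %), CuI (2 mol %), Et3N (3 equiv), CO (1 atm), THF, 23 °C
Reagents that add atoms: carbon monoxide [C-]#[O+]
Why: Carbonylative Sonogashira coupling (oxidative addition of the vinyl iodide, CO insertion to the acyl-palladium species, alkynyl transfer and reductive elimination) gives the dienynone with the E-alkene retained; the E geometry also prevents lactonisation by the side-chain hydroxyls.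

**Step 12**
Reactants: 19 1-[(4R,5S)-5-[(6E,8R,9S,10S)-8,9-dihydroxy-8,10-dimethyl-5-oxododeca-1,6-dien-3-yn-2-yl]-2,2,4-trimethyl-1,3-dioxolan-4-yl]ethan-1-one
Product: 22 (7R,8S,8aS)-3-[(1E,3R,4S,5S)-3,4-dihydroxy-3,5-dimethylhept-1-en-1-yl]-7,8-O-isopropylidene-7,8-dihydroxy-7-methyl-8,8a-dihydro-1H-isochromen-6(7H)-one, via Z-dienone 20 (not isolated), via 2H-pyran 21 (not isolated)
Conditions: LiN(SiMe3)2 (3.3 equiv), THF (0.01 M), −78 → −20 °C; AcOH (4 equiv), −78 → 23 °C; then Et3N (2 equiv), CHCl3, 40 °C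
Reagents that add atoms: none
Why: The only possible ketone enolate (C5) adds 6-exo-dig to the acetylenic β-carbon C4a (intramolecular Michael addition), the resulting Z-1-oxatriene closes by thermal oxa-6π electrocyclization to 2H-pyran 21, and amine-mediated β,γ→α,β enone tautomerization protonates C8a under thermodynamic control to give the 8aS epimer (C1 equatorial, trans to O8, avoiding a 1,3-diaxial clash with the axial 7-methyl).

**Step 13**
Reactants: 22 (7R,8S,8aS)-3-[(1E,3R,4S,5S)-3,4-dihydroxy-3,5-dimethylhept-1-en-1-yl]-7,8-O-isopropylidene-7,8-dihydroxy-7-methyl-8,8a-dihydro-1H-isochromen-6(7H)-one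
Product: 23 (7R,8S,8aS)-3-[(1E,3R,4S,5S)-3,4-dihydroxy-3,5-dimethylhept-1-en-1-yl]-7,8-dihydroxy-7-methyl-8,8a-dihydro-1H-isochromen-6(7H)-one
Conditions: AcOH/H2O (4:1), 40 °C
Reagents that add atoms: none
Why: Mild acid hydrolysis of the strained trans-fused isopropylidene acetal frees the 7,8-diol under conditions too weak to ionise the tertiary allylic alcohol or open the vinylogous ester.

**Compound list**
1 | dimethyl (4R,5R)-2,2-dimethyl-1,3-dioxolane-4,5-dicarboxylate (acetonide of dimethyl L-tartrate) | COC(=O)[C@@H]1OC(C)(C)O[C@H]1C(=O)OC | starting material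
2 | dimethyl (4R,5R)-2,2,4-trimethyl-1,3-dioxolane-4,5-dicarboxylate | COC(=O)[C@]1(C)OC(C)(C)O[C@H]1C(=O)OC | intermediate
3 | (4R,5R)-N4,N5-dimethoxy-N4,N5,2,2,4-pentamethyl-1,3-dioxolane-4,5-dicarboxamide | CON(C)C(=O)[C@]1(C)OC(C)(C)O[C@H]1C(=O)N(C)OC | intermediate
4 | ethynyl(trimethyl)silane | C#C[Si](C)(C)C | starting material
5 | (4R,5R)-N-methoxy-N,2,2,4-tetramethyl-5-[3-(trimethylsilyl)prop-2-ynoyl]-1,3-dioxolane-4-carboxamide | CON(C)C(=O)[C@]1(C)OC(C)(C)O[C@H]1C(=O)C#C[Si](C)(C)C | intermediate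
6 | (4R,5S)-N-methoxy-N,2,2,4-tetramethyl-5-[4-(trimethylsilyl)but-1-en-3-yn-2-yl]-1,3-dioxolane-4-carboxamide | CON(C)C(=O)[C@]1(C)OC(C)(C)O[C@H]1C(=C)C#C[Si](C)(C)C | intermediate
7 | 1-[(4R,5S)-2,2,4-trimethyl-5-[4-(trimethylsilyl)but-1-en-3-yn-2-yl]-1,3-dioxolan-4-yl]ethan-1-one (silyl enyne ketone) | CC(=O)[C@]1(C)OC(C)(C)O[C@H]1C(=C)C#C[Si](C)(C)C | intermediate
8 | 1-[(4R,5S)-5-(but-1-en-3-yn-2-yl)-2,2,4-trimethyl-1,3-dioxolan-4-yl]ethan-1-one | CC(=O)[C@]1(C)OC(C)(C)O[C@H]1C(=C)C#C | intermediate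
9 | L-isoleucine [(2S,3S)-2-amino-3-methylpentanoic acid] | CC[C@H](C)[C@H](N)C(=O)O | starting material
10 | (2S,3S)-2-diazonio-3-methylpentanoate (diazonium carboxylate) | CC[C@H](C)[C@H]([N+]#N)C(=O)[O-] | intermediate
11 | (3R)-3-[(2S)-butan-2-yl]oxiran-2-one (alpha-lactone) | CC[C@H](C)[C@H]1OC1=O | intermediate
12 | (2S,3S)-2-hydroxy-3-methylpentanoic acid | CC[C@H](C)[C@H](O)C(=O)O | intermediate
13 | (5S)-5-[(2S)-butan-2-yl]-2,2-dimethyl-1,3-dioxolan-4-one | CC[C@H](C)[C@@H]1OC(C)(C)OC1=O | intermediate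
14 | (4S,5S)-4-hydroxy-5-methyl-1-(trimethylsilyl)hept-1-yn-3-one | CC[C@H](C)[C@H](O)C(=O)C#C[Si](C)(C)C | intermediate
15 | (3R,4S,5S)-3,5-dimethyl-1-(trimethylsilyl)hept-1-yne-3,4-diol (silyl alkyne diol) | CC[C@H](C)[C@H](O)[C@](C)(O)C#C[Si](C)(C)C | intermediate
16 | (3R,4S,5S)-3,5-dimethylhept-1-yne-3,4-diol | CC[C@H](C)[C@H](O)[C@](C)(O)C#C | intermediate
17 | (1E,3R,4S,5S)-3,5-dimethyl-1-(tributylstannyl)hept-1-ene-3,4-diol (E-vinylstannane) | CC[C@H](C)[C@H](O)[C@](C)(O)/C=C/[Sn](CCCC)(CCCC)CCCC | intermediate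
18 | (1E,3R,4S,5S)-1-iodo-3,5-dimethylhept-1-ene-3,4-diol | CC[C@H](C)[C@H](O)[C@](C)(O)/C=C/I | intermediate
19 | 1-[(4R,5S)-5-[(6E,8R,9S,10S)-8,9-dihydroxy-8,10-dimethyl-5-oxododeca-1,6-dien-3-yn-2-yl]-2,2,4-trimethyl-1,3-dioxolan-4-yl]ethan-1-one | CC[C@H](C)[C@H](O)[C@](C)(O)/C=C/C(=O)C#CC(=C)[C@@H]1OC(C)(C)O[C@@]1(C)C(C)=O | intermediate
20 | (3aR,6Z,7aS)-6-[(4E,6R,7S,8S)-6,7-dihydroxy-6,8-dimethyl-2-oxodec-4-en-1-ylidene]-2,2,3a-trimethyl-7-methylidenetetrahydro-1,3-benzodioxol-4(3aH)-one (Z-dienone) | CC[C@H](C)[C@H](O)[C@](C)(O)/C=C/C(=O)/C=C1/CC(=O)[C@]2(C)OC(C)(C)O[C@H]2C1=C | intermediate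
21 | (7R,8S)-3-[(1E,3R,4S,5S)-3,4-dihydroxy-3,5-dimethylhept-1-en-1-yl]-7,8-O-isopropylidene-7,8-dihydroxy-7-methyl-7,8-dihydro-1H-isochromen-6(5H)-one (2H-pyran) | CC[C@H](C)[C@H](O)[C@](C)(O)/C=C/C1=CC2=C(CO1)[C@@H]3OC(C)(C)O[C@@]3(C)C(=O)C2 | intermediate
22 | (7R,8S,8aS)-3-[(1E,3R,4S,5S)-3,4-dihydroxy-3,5-dimethylhept-1-en-1-yl]-7,8-O-isopropylidene-7,8-dihydroxy-7-methyl-8,8a-dihydro-1H-isochromen-6(7H)-one | CC[C@H](C)[C@H](O)[C@](C)(O)/C=C/C1=CC2=CC(=O)[C@]3(C)OC(C)(C)O[C@H]3[C@@H]2CO1 | intermediate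
23 | (7R,8S,8aS)-3-[(1E,3R,4S,5S)-3,4-dihydroxy-3,5-dimethylhept-1-en-1-yl]-7,8-dihydroxy-7-methyl-8,8a-dihydro-1H-isochromen-6(7H)-one | CC[C@H](C)[C@H](O)[C@](C)(O)/C=C/C1=CC2=CC(=O)[C@](C)(O)[C@@H](O)[C@@H]2CO1 | target

**Step count**
Total: 13 steps (steps 1–5 core fragment, steps 6–10 side-chain fragment, steps 11–13 union and endgame).
Longest linear sequence: 8 steps (1 → 2 → 3 → 5 → 6 → 8 → 19 → 22 → 23; the branch from 9 is equally long).

**Three steps most likely to fail, each with a fallback**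

Step 12 (ring-forming cascade). The enolate could instead attack the terminal methylene C1 (6-endo-trig, 1,6-addition) or react through oxygen, and three equivalents of strong base act on a polyfunctional dienynone. The fallback sets out from 19 and makes the C5–C4a bond by amine relay instead of by an enolate. Pyrrolidine (1.05 equiv, MeOH, 0 °C) adds to the acetylenic carbon C4a to give the enaminone 1-[(4R,5S)-5-[(6E,8R,9S,10S)-8,9-dihydroxy-8,10-dimethyl-5-oxo-3-(pyrrolidin-1-yl)dodeca-1,3,6-trien-2-yl]-2,2,4-trimethyl-1,3-dioxolan-4-yl]ethan-1-one F1. Warming F1 in AcOH/NaOAc buffer (toluene, 60 °C) lets the ketone enol attack the protonated enaminone carbon in a six-membered Mannich-type closure. Pyrrolidine is then eliminated, giving dienone 20 or its enone tautomer, which electrocyclizes and tautomerizes as before. The fallback comes back to the route at 22.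

Step 11 (carbonylative Sonogashira coupling). Direct non-carbonylative coupling, alkyne homocoupling or amine addition to the product ynone may dominate. The fallback sets out from 13 and 8 and joins the fragments by carbonyl addition and oxidation.
- Lithiated 3,3-diethoxyprop-1-yne adds to 13 (THF, −78 °C) to give (5S,6S)-1,1-diethoxy-5-hydroxy-6-methyloct-2-yn-4-one F2.
- Chelation-controlled MeMgBr addition gives (4R,5S,6S)-1,1-diethoxy-4,6-dimethyloct-2-yne-4,5-diol F3.
- NaAlH2(OCH2CH2OMe)2 (THF, 0 °C; hydroxyl-directed trans-hydroalumination) followed by 1 M HCl work-up gives (2E,4R,5S,6S)-4,5-dihydroxy-4,6-dimethyloct-2-enal F4.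
- Separately, 8 with N-iodosuccinimide and AgNO3 (cat.) in acetone gives the iodoalkyne 1-[(4R,5S)-5-(4-iodobut-1-en-3-yn-2-yl)-2,2,4-trimethyl-1,3-dioxolan-4-yl]ethan-1-one F5.
- CrCl2 (4 equiv, THF, 23 °C) couples F5 with F4 aldehyde-selectively in the presence of the ketone, giving the carbinol 1-[(4R,5S)-5-[(6E,8R,9S,10S)-5,8,9-trihydroxy-8,10-dimethyldodeca-1,6-dien-3-yn-2-yl]-2,2,4-trimethyl-1,3-dioxolan-4-yl]ethan-1-one F6 as a C5 epimer mixture.
- MnO2 (CH2Cl2) oxidises only the allylic/propargylic alcohol, and the fallback comes back to the route at 19.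

Step 3 (mono-alkynylation of the bis-amide). Selectivity between the two Weinreb amides rests only on the steric difference between the CH and the quaternary carbon. The fallback sets out from 2 and differentiates the two carboxyl groups by hydrolysis instead.
- KOH (1.0 equiv, MeOH/H2O, 0 °C) saponifies the less hindered ester to (4R,5R)-5-(methoxycarbonyl)-2,2,5-trimethyl-1,3-dioxolane-4-carboxylic acid F7.
- MeNH(OMe)·HCl, EDC·HCl and iPr2NEt (CH2Cl2) give methyl (4R,5R)-5-[methoxy(methyl)carbamoyl]-2,2,4-trimethyl-1,3-dioxolane-4-carboxylate F8.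
- Lithiated 4 (THF, −78 °C) gives methyl (4R,5R)-2,2,4-trimethyl-5-[3-(trimethylsilyl)prop-2-ynoyl]-1,3-dioxolane-4-carboxylate F9.
- Zn/CH2Br2/TiCl4 gives methyl (4R,5S)-2,2,4-trimethyl-5-[4-(trimethylsilyl)but-1-en-3-yn-2-yl]-1,3-dioxolane-4-carboxylate F10.
- MeNH(OMe)·HCl with excess MeMgBr (THF, −10 °C, one pot) converts the ester to the methyl ketone 7, and K2CO3/MeOH brings the fallback back to the route at 8.

**Further compounds**
F1 | step 12 | 1-[(4R,5S)-5-[(6E,8R,9S,10S)-8,9-dihydroxy-8,10-dimethyl-5-oxo-3-(pyrrolidin-1-yl)dodeca-1,3,6-trien-2-yl]-2,2,4-trimethyl-1,3-dioxolan-4-yl]ethan-1-one | CC[C@H](C)[C@H](O)[C@](C)(O)/C=C/C(=O)C=C(N1CCCC1)C(=C)[C@@H]2OC(C)(C)O[C@@]2(C)C(C)=O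
F2 | step 11 | (5S,6S)-1,1-diethoxy-5-hydroxy-6-methyloct-2-yn-4-one | CC[C@H](C)[C@H](O)C(=O)C#CC(OCC)OCC
F3 | step 11 | (4R,5S,6S)-1,1-diethoxy-4,6-dimethyloct-2-yne-4,5-diol | CC[C@H](C)[C@H](O)[C@](C)(O)C#CC(OCC)OCC
F4 | step 11 | (2E,4R,5S,6S)-4,5-dihydroxy-4,6-dimethyloct-2-enal | CC[C@H](C)[C@H](O)[C@](C)(O)/C=C/C=O
F5 | step 11 | 1-[(4R,5S)-5-(4-iodobut-1-en-3-yn-2-yl)-2,2,4-trimethyl-1,3-dioxolan-4-yl]ethan-1-one | CC(=O)[C@]1(C)OC(C)(C)O[C@H]1C(=C)C#CI
F6 | step 11 | 1-[(4R,5S)-5-[(6E,8R,9S,10S)-5,8,9-trihydroxy-8,10-dimethyldodeca-1,6-dien-3-yn-2-yl]-2,2,4-trimethyl-1,3-dioxolan-4-yl]ethan-1-one (C5 epimers) | CC[C@H](C)[C@H](O)[C@](C)(O)/C=C/C(O)C#CC(=C)[C@@H]1OC(C)(C)O[C@@]1(C)C(C)=O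
F7 | step 3 | (4R,5R)-5-(methoxycarbonyl)-2,2,5-trimethyl-1,3-dioxolane-4-carboxylic acid | COC(=O)[C@]1(C)OC(C)(C)O[C@H]1C(=O)O
F8 | step 3 | methyl (4R,5R)-5-[methoxy(methyl)carbamoyl]-2,2,4-trimethyl-1,3-dioxolane-4-carboxylate | COC(=O)[C@]1(C)OC(C)(C)O[C@H]1C(=O)N(C)OC
F9 | step 3 | methyl (4R,5R)-2,2,4-trimethyl-5-[3-(trimethylsilyl)prop-2-ynoyl]-1,3-dioxolane-4-carboxylate | COC(=O)[C@]1(C)OC(C)(C)O[C@H]1C(=O)C#C[Si](C)(C)C
F10 | step 3 | methyl (4R,5S)-2,2,4-trimethyl-5-[4-(trimethylsilyl)but-1-en-3-yn-2-yl]-1,3-dioxolane-4-carboxylate | COC(=O)[C@]1(C)OC(C)(C)O[C@H]1C(=C)C#C[Si](C)(C)C
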